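**Remark on the chemistry.** Germacrane numbering is used throughout: ring C1–C10, C14 the ester carbon on C10, C15 the methyl on C4, lactone O–C6 and C7–C11(=C13)–C12. Two stereo-elements are erased later and are therefore not controlled: the geometry of the C1=C10 enoate in 7–9 and 12–16 (drawn as the expected E isomer) and the bromide centre C1 in 17–19 (drawn without configuration, both epimers).

## Analysis of the target

- Target 28 is a melampolide: a ten-membered carbocycle with a trisubstituted C1=C10 alkene whose ring bonds (to C2 and C9) are cis, and a trisubstituted E C4=C5 alkene.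
- A trans-fused α-methylene-γ-butyrolactone spans C6 (oxygen) and C7 (C11=C13, C12 carbonyl).
- Four contiguous stereocentres sit on one flank: C6 (R), C7 (S), C8 (S), C9 (S). H6 and H7 are trans; O8 is anti to C11 along C6–C7–C8–C9; O8 and O9 are syn along C7–C8–C9–C10 (8β, 9α on the ring).
- Three different acyl groups must be placed without scrambling: the methyl ester C14 on C10, an acetate on O9 and a 2-(hydroxymethyl)acrylate on O8.
- Sensitive features are the two Michael acceptors, the allylic C6–O lactone bond, the vicinal O8/O9 esters (acyl migration) and the 1,5-diene in a medium ring (Cope and transannular reactions).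
- The difficulty is to close a ten-membered ring with both alkene geometries fixed while setting C8 and C9 with their oxygens differentiated.
- The strategy rests on the segment C1=C10(CO2Me)–C9(OAc)–C8(O): it is the pattern left when an allylmetal with an ester on its central carbon and an acetoxy group on its γ-carbon adds to a C8 aldehyde with allylic transposition.

## Retrosynthetic reasoning

**O8 ester (28 ⇒ 27 ⇒ 21 + 25).** The O8–acyl bond is cut last. The hydroxymethyl acrylate is the most fragile part of 28 and would not survive organometallic steps. It is introduced as the silyl-protected acid 25 so that its own hydroxyl cannot compete in the acylation. Forward, the step must acylate the hindered 8-hydroxyl of 21 faster than the neighbouring acetate can migrate. Acid 25 comes from 22 through 23.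

**Ring closure (21 ⇒ 19).** The C8–C9 ring bond is cut with allylic transposition, so that C1=C10 becomes C9=C10 and C1 takes a bromide. This is the only ring bond flanked by both carbinol carbons. Cutting it turns the two stereocentres into an aldehyde (C8) and an enol acetate carbon (C9), and leaves the acetate, the C14 ester and the ring alkene as parts of one allyl unit. The forward reaction in 19 has to form the ring, C8 and C9 and the ring-cis alkene in one chromium-mediated addition.

**Activating the two ends (19 ⇒ 18 ⇒ 17 ⇒ 16).** The C8 aldehyde is made last, from alcohol 18, because C7–H in 19 is activated by the aldehyde and the enoate. The C1–Br and O–acetyl bonds of 17 are cut together: they are the two halves of a 1,4-addition of an acetyl halide across the formyl enoate 16. Alcohol 18 has to be masked during that addition, which is why the silyl ether 17 intervenes.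

**Lactone and C8 hydroxyl (16 ⇒ 15 ⇒ 14 ⇒ 13).** The aldehyde of 16 is stored as the dimethyl acetal 15. The C12–O6 lactone bond of 14 is cut and C12 is re-joined to O8, which gives the isomeric lactone 13. This translactonisation lets the C7–C8 unit be brought in as a ring, and a ring fixes the geometry of the allyl reagent.

**C6–C7 bond (13 ⇒ 9 + 11).** This bond is cut because it joins the two halves at the only point where both C6 and C7 can be set in one step. Enal 9 carries C1–C6 plus C9, C10 and C14; bromolactone 11 carries C7, C8 and C11–C13. The forward allylation has to be anti-selective (trans lactone later) and enantioselective. Bromide 11 comes from 10 by allylic bromination.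

**Enal 9 (9 ⇒ 8 ⇒ 5 ⇒ 2 + 3; 2 ⇒ 1).** The C1=C10 bond of 8 is cut to aldehyde 2 and the enolate of 3 (aldol 5, then elimination). Doing this early, on a simple aldehyde, keeps strong base away from the α-methylene lactone. Aldehyde 2 arises by cleaving the terminal alkene of 1, so the E geometry of C4=C5 is bought with the starting terpene and not made.

## Alternatives that were turned down

**Alternative 1: enone–cyclobutene photocycloaddition, then cycloreversion.**
- Disconnection: both ring alkenes are traced back to one cyclobutane, by re-forming the σ bonds C5–C10 and C1–C4.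
- Forward key step: irradiation joins C1–C10 and C4–C5 to give photoadduct A1 from the bicyclic enone ester A2 and 1-methylcyclobutene A3. Heating A1 later cleaves C5–C10 and C1–C4 to release the 1,5-diene.
- For: C6, C7 and C8 are set on the rigid six-membered ring of A2, two C–C bonds form at once, no high dilution is needed, and C14 is in place.
- Against: the orientation of A3 (C4, with its methyl, must bond to C5) has no strong bias. The cycloreversion needs high temperature, and a 1,5-diene made that way can continue by Cope rearrangement or emerge with the wrong alkene geometry. A1 leaves C9 as a ketone and C11 saturated, so a stereoselective reduction in a ten-membered ring, acetylation and α-methylenation follow, and the O8 exchange comes on top.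
- Comparison: A1 is stronger on forming the carbon skeleton on a small rigid scaffold. The chosen route instead delivers C9 at its final oxidation level with its acetate in the ring-forming step and never heats the 1,5-diene.

**Alternative 2: anionic oxy-Cope ring expansion.**
- Disconnection: C6–C7 is cut and C4–C9 re-formed, folding the ten-membered ring into a six-membered ring (C9, C10, C1–C4) with alkenyl groups on C9 and C4.
- Forward key step: the C9 potassium alkoxide undergoes a [3,3] shift across C7=C8–C9–C4–C5=C6 and opens to cyclodecadienone A4.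
- For: this is well-established chemistry for cyclodecadienones, needs no dilution, and the ordered transition state sets C6, C7 and the E C4=C5 alkene together.
- Against: in A4, C8 is a bare methylene, C9 a ketone, C14 an ether-protected alcohol and the lactone is not yet formed. C8 would need α-oxidation, C9 a stereoselective reduction, C14 and C12 oxidation to the acid level, and O6 deprotection and lactonisation, all on a flexible ring.
- Comparison: it is clearly stronger on precedent for the ring-forming step. The chosen route offers oxidation-state economy instead: C8, C9 and C14 appear at their final levels, with O8 and O9 already differentiated.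

**Alternative 3: boronate fragmentation of a cis-fused decalin.**
- Disconnection: the C5–C10 σ bond is re-formed, giving a decalin with boron on C4 and a sulfonate on C1.
- Forward key step: activation of the boronate cleaves C5–C10 with loss of the C1 leaving group and gives protected melampolide A5.
- For: both alkene geometries follow stereospecifically from the decalin, all four stereocentres are set on a rigid bicycle, and O8 and O9 in A5 carry different protecting groups.
- Against: the precursor is dense. It needs a quaternary C10 bearing the ester and a tertiary boronate on C4 (which also bears C15), which ordinary hydroboration does not deliver, with the correct antiperiplanar alignment. After the fragmentation, α-methylenation of the lactone next to the ring enoate and two protecting-group exchanges remain.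
- Comparison: it is stronger on certainty of alkene geometry and relative configuration. The chosen route offers convergence and a much shorter path, at the price of an unprecedented ring closure.

Key step: step 13

## Route

Step 1
Reactants: 1 geranyl acetate
Product: 2 (2E)-3-methyl-6-oxohex-2-en-1-yl acetate
Conditions: O3, pyridine, CH2Cl2, −78 °C; then Me2S
Reagents that add atoms: ozone, [O-][O+]=O
Why: Chemoselective ozonolysis; the terminal alkene is more electron-rich than the one deactivated by the allylic acetate, so one equivalent of ozone should cleave it alone, and the E geometry of C4=C5 is inherited from 1.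

Step 2
Reactants: 3 methyl 3,3-dimethoxypropanoate; 2 (2E)-3-methyl-6-oxohex-2-en-1-yl acetate
Product: 5 methyl (6E)-8-acetoxy-2-(dimethoxymethyl)-3-hydroxy-6-methyloct-6-enoate (diastereomer mixture), via lithium enolate 4 (not isolated)
Conditions: LiN(i-Pr)2, THF, −78 °C; then 2, −78 °C; aq. NH4Cl
Reagents that add atoms: none
Why: Directed aldol addition of a preformed lithium ester enolate; at −78 °C the enolate should not lose methoxide and should add to the aldehyde faster than to the acetate, and the two new stereocentres are removed in step 3.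

Step 3
Reactants: 5 methyl (6E)-8-acetoxy-2-(dimethoxymethyl)-3-hydroxy-6-methyloct-6-enoate
Product: 8 methyl (2E,6E)-2-(dimethoxymethyl)-8-hydroxy-6-methylocta-2,6-dienoate, via mesylate 6 (not isolated), via enoate acetate 7 (not isolated)
Conditions: MsCl, Et3N, CH2Cl2, 0 °C; then DBU, MeOH, rt
Reagents that add atoms: none
Why: Mesylation and E1cB elimination give the trisubstituted enoate (alkyl chain trans to the ester expected), and DBU-catalysed methanolysis removes the primary acetate in the same pot; the enoate geometry is of no consequence because C1 becomes sp3 in step 10.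

Step 4
Reactants: 8 methyl (2E,6E)-2-(dimethoxymethyl)-8-hydroxy-6-methylocta-2,6-dienoate
Product: 9 methyl (2E,6E)-2-(dimethoxymethyl)-6-methyl-8-oxoocta-2,6-dienoate
Conditions: MnO2, CH2Cl2, rt
Reagents that add atoms: none
Why: Allylic alcohol oxidation with MnO2 is neutral, leaves the acetal and enoate alone and should keep the E geometry of the enal.

Step 5
Reactants: 10 α-methylene-γ-butyrolactone
Product: 11 3-(bromomethyl)furan-2(5H)-one
Conditions: NBS, AIBN (cat.), PhCF3, reflux
Reagents that add atoms: N-bromosuccinimide, O=C1CCC(=O)N1Br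
Why: Wohl–Ziegler bromination; hydrogen abstraction at the ring allylic carbon gives an allyl radical that takes bromine at the exocyclic terminus to give the conjugated butenolide, and the regioisomeric allylic bromide would give the same allylchromium in step 6.

Step 6
Reactants: 9 methyl (2E,6E)-2-(dimethoxymethyl)-6-methyl-8-oxoocta-2,6-dienoate; 11 3-(bromomethyl)furan-2(5H)-one
Product: 13 methyl (2E,6E,8R)-2-(dimethoxymethyl)-8-hydroxy-6-methyl-8-[(3R)-4-methylidene-5-oxooxolan-3-yl]octa-2,6-dienoate, via trimethylsilyl ether 12 (not isolated)
Conditions: CrCl2 (10 mol %), chiral 1,8-bis(oxazolin-2-yl)carbazole ligand (12 mol %), Mn powder, Me3SiCl, i-Pr2NEt, THF, rt; then n-Bu4NF, AcOH, THF, 0 °C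
Reagents that add atoms: none
Why: Catalytic asymmetric Nozaki–Hiyama 2-(alkoxycarbonyl)allylation with Mn as terminal reductant and Me3SiCl for turnover; the ring of 11 locks the allylchromium in the E-crotyl-type geometry, so the chair transition state gives the anti C6/C7 adduct. The ligand enantiomer that delivers the allyl group to the Si face of the aldehyde sets C6 (R), and C7 follows through the chair.

Step 7
Reactants: 13 methyl (2E,6E,8R)-2-(dimethoxymethyl)-8-hydroxy-6-methyl-8-[(3R)-4-methylidene-5-oxooxolan-3-yl]octa-2,6-dienoate
Product: 14 methyl (2E,6E)-2-(dimethoxymethyl)-7-[(2R,3R)-3-(hydroxymethyl)-4-methylidene-5-oxooxolan-2-yl]-6-methylhepta-2,6-dienoate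
Conditions: DBU (0.2 equiv), CH2Cl2, 0 °C to rt
Reagents that add atoms: none
Why: Base-catalysed translactonisation (intramolecular transesterification): the C6 oxygen attacks C12 and releases the primary C8 hydroxyl; the trans-disubstituted lactone with the free primary alcohol should be the more stable isomer, and no stereocentre is touched, so anti becomes trans.

Step 8
Reactants: 14 methyl (2E,6E)-2-(dimethoxymethyl)-7-[(2R,3R)-3-(hydroxymethyl)-4-methylidene-5-oxooxolan-2-yl]-6-methylhepta-2,6-dienoate
Product: 15 tert-butyldiphenylsilyl ether of 14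
Conditions: t-BuPh2SiCl, imidazole, CH2Cl2, 0 °C to rt
Reagents that add atoms: tert-butyl(chloro)diphenylsilane, CC(C)(C)[Si](Cl)(c1ccccc1)c1ccccc1
Why: Standard silylation of a primary alcohol; this silyl group is chosen because it should survive the aqueous acid of step 9 and the acyl bromide of step 10.

Step 9
Reactants: 15 tert-butyldiphenylsilyl ether of 14
Product: 16 methyl (2E,6E)-7-[(2R,3R)-3-{[tert-butyl(diphenyl)silyl]oxymethyl}-4-methylidene-5-oxooxolan-2-yl]-2-formyl-6-methylhepta-2,6-dienoate
Conditions: Amberlyst-15, acetone/H2O, rt
Reagents that add atoms: water, O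
Why: Acid-catalysed acetal hydrolysis under conditions mild enough for the silyl ether and the allylic lactone; the formyl enoate is used without storage.

Step 10
Reactants: 16 methyl (2E,6E)-7-[(2R,3R)-3-{[tert-butyl(diphenyl)silyl]oxymethyl}-4-methylidene-5-oxooxolan-2-yl]-2-formyl-6-methylhepta-2,6-dienoate
Product: 17 methyl (2Z)-3-acetoxy-2-{(4E)-1-bromo-5-[(2R,3R)-3-{[tert-butyl(diphenyl)silyl]oxymethyl}-4-methylidene-5-oxooxolan-2-yl]-4-methylpent-4-en-1-yl}prop-2-enoate (both epimers at the bromide carbon)
Conditions: AcBr, ZnBr2 (cat.), CH2Cl2, −20 to 0 °C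
Reagents that add atoms: acetyl bromide, CC(=O)Br
Why: Conjugate addition of an acyl halide to an α,β-unsaturated aldehyde, the reaction by which 3-bromopropenyl acetate is made from acrolein: bromide ends on C1 and the enol oxygen is acetylated, any 1,2-adduct rearranging by allylic shift. The enol acetate should settle with the acetoxy group trans to the ester, as β-oxyacrylates do, and the C1 configuration does not matter.

Step 11
Reactants: 17 silyl-protected γ-acetoxyallyl bromide
Product: 18 methyl (2Z)-3-acetoxy-2-{(4E)-1-bromo-5-[(2R,3R)-3-(hydroxymethyl)-4-methylidene-5-oxooxolan-2-yl]-4-methylpent-4-en-1-yl}prop-2-enoate (both epimers at the bromide carbon)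
Conditions: HF·pyridine, THF, 0 °C to rt
Reagents that add atoms: none
Why: Desilylation with an acidic, weakly nucleophilic fluoride source, chosen so that neither the allylic bromide is displaced nor the enol acetate cleaved.

Step 12
Reactants: 18 hydroxy γ-acetoxyallyl bromide
Product: 19 methyl (2Z)-3-acetoxy-2-{(4E)-1-bromo-5-[(2R,3S)-3-formyl-4-methylidene-5-oxooxolan-2-yl]-4-methylpent-4-en-1-yl}prop-2-enoate (both epimers at the bromide carbon)
Conditions: Dess–Martin periodinane, CH2Cl2, 0 °C to rt; filtration; used at once
Reagents that add atoms: none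
Why: Dess–Martin oxidation is neutral and fast, which matters because C7–H of 19 is activated by the aldehyde and the enoate; the aldehyde is not purified on silica.

Step 13
Reactants: 19 lactone aldehyde with γ-acetoxyallyl bromide
Product: 21 methyl 9α-acetoxy-8β-hydroxygermacra-1(10),4E,11(13)-trien-6α,12-olid-14-oate (7α-H; C2 and C9 cis across C1=C10; stereocentres as in 28), via allylchromium dichloride 20 (not isolated)
Conditions: CrCl2 (6 equiv), THF, 0 °C to rt, slow addition of 19 (final about 2 mM); aq. NH4Cl, 0 °C
Reagents that add atoms: none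
Why: Proposed new method: CrCl2 reduces the C1 bromide by two one-electron transfers to the trivalent allylchromium 20, which adds through its γ-carbon C9 to the C8 aldehyde in a six-membered chair (Cr, O8, C8, C9, C10, C1), forming C8–C9 and moving the alkene to C1=C10; the closest known reactions are intermolecular chromium- or indium-mediated γ-acyloxyallylations of aldehydes and intramolecular Nozaki–Hiyama 2-(alkoxycarbonyl)allylations that close ten-membered rings, and the new element is their union in one substrate. The ten-membered carbocycle closes in the 10-exo-trig mode at the aldehyde carbon (SE2' at the allylmetal), and attack through C1 is excluded because it would give an eight-membered ring containing the E C4=C5 alkene. C9 is controlled by the enol acetate geometry: with the acetoxy oxygen cis to C1 it is axial in the chair while C7 is equatorial, which gives the 8,9-syn (8β-O, 9α-OAc) pair. C8 is controlled by C7: the tether holds C9 gauche to C6, and of the remaining approaches the Felkin–Anh one (anti to the C7–C11 bond, past H7, carbonyl oxygen between C6 and C11) gives the 8β-alkoxide. The ring-cis C1=C10 alkene needs C2 pseudo-axial on C1, which is favoured by allylic 1,2-strain with the C10 ester and by the shorter span from an axial C2 to the equatorial C7. Both C1 epimers of 19 converge because the allylchromium should epimerise faster than it adds. The α-methylene lactone and the esters should be inert to divalent chromium, and high dilution suppresses intermolecular coupling.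

Step 14
Reactants: 22 methyl 2-(hydroxymethyl)acrylate
Product: 23 methyl 2-{[tert-butyl(dimethyl)silyl]oxymethyl}acrylate
Conditions: t-BuMe2SiCl, imidazole, CH2Cl2, 0 °C to rt
Reagents that add atoms: tert-butyl(chloro)dimethylsilane, CC(C)(C)[Si](C)(C)Cl
Why: Standard silylation of a primary allylic alcohol, needed so that the acid cannot acylate itself in step 16.

Step 15
Reactants: 23 methyl 2-{[tert-butyl(dimethyl)silyl]oxymethyl}acrylate
Product: 25 2-{[tert-butyl(dimethyl)silyl]oxymethyl}acrylic acid, via lithium carboxylate 24 (not isolated)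
Conditions: LiOH, THF/H2O, 0 °C to rt; then 1 M HCl to pH 3–4, 0 °C
Reagents that add atoms: lithium hydroxide, [Li+].[OH-]
Why: Saponification of a methyl ester; the primary silyl ether tolerates LiOH and the brief cold acidification.

Step 16
Reactants: 25 2-{[tert-butyl(dimethyl)silyl]oxymethyl}acrylic acid; 21 8-hydroxy-9-acetoxy melampolide
Product: 27 methyl (6R,7S,8S,9S)-9α-acetoxy-8β-(2-{[tert-butyl(dimethyl)silyl]oxymethyl}acryloyloxy)germacra-1(10),4E,11(13)-trien-6α,12-olid-14-oate, via mixed anhydride 26 (not isolated)
Conditions: 2,4,6-Cl3C6H2COCl, Et3N, toluene, rt; then 21, DMAP, 0 °C to rt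
Reagents that add atoms: none
Why: Yamaguchi esterification suits a hindered secondary alcohol; the low temperature and preformed anhydride are meant to make acylation of O8 faster than acetyl migration from O9.

Step 17
Reactants: 27 silyl-protected target
Product: 28 methyl (6R,7S,8S,9S)-9α-acetoxy-8β-[2-(hydroxymethyl)acryloyloxy]germacra-1(10),4E,11(13)-trien-6α,12-olid-14-oate (target)
Conditions: HF·pyridine, THF, 0 °C
Reagents that add atoms: none
Why: Acidic fluoride removes the primary silyl ether without base, so neither ester migrates and neither Michael acceptor is attacked.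

## Compound list

1 | geranyl acetate, (2E)-3,7-dimethylocta-2,6-dien-1-yl acetate | CC(C)=CCC/C(C)=C/COC(C)=O | starting material
2 | (2E)-3-methyl-6-oxohex-2-en-1-yl acetate | O=CCC/C(C)=C/COC(C)=O | intermediate
3 | methyl 3,3-dimethoxypropanoate | COC(=O)CC(OC)OC | starting material
4 | lithium enolate of 3 | [Li+].COC([O-])=CC(OC)OC | intermediate
5 | methyl (6E)-8-acetoxy-2-(dimethoxymethyl)-3-hydroxy-6-methyloct-6-enoate, diastereomer mixture | COC(=O)C(C(OC)OC)C(O)CC/C(C)=C/COC(C)=O | intermediate
6 | 3-methanesulfonate of 5 | COC(=O)C(C(OC)OC)C(OS(C)(=O)=O)CC/C(C)=C/COC(C)=O | intermediate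
7 | methyl (2E,6E)-8-acetoxy-2-(dimethoxymethyl)-6-methylocta-2,6-dienoate | COC(=O)/C(C(OC)OC)=C/CC/C(C)=C/COC(C)=O | intermediate
8 | methyl (2E,6E)-2-(dimethoxymethyl)-8-hydroxy-6-methylocta-2,6-dienoate | COC(=O)/C(C(OC)OC)=C/CC/C(C)=C/CO | intermediate
9 | methyl (2E,6E)-2-(dimethoxymethyl)-6-methyl-8-oxoocta-2,6-dienoate | COC(=O)/C(C(OC)OC)=C/CC/C(C)=C/C=O | intermediate
10 | α-methylene-γ-butyrolactone, 3-methylideneoxolan-2-one | C=C1CCOC1=O | starting material
11 | 3-(bromomethyl)furan-2(5H)-one | BrCC1=CCOC1=O | intermediate
12 | trimethylsilyl ether of 13 | C=C1C(=O)OC[C@@H]1[C@H](O[Si](C)(C)C)/C=C(\C)CC/C=C(/C(=O)OC)C(OC)OC | intermediate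
13 | methyl (2E,6E,8R)-2-(dimethoxymethyl)-8-hydroxy-6-methyl-8-[(3R)-4-methylidene-5-oxooxolan-3-yl]octa-2,6-dienoate (anti adduct) | C=C1C(=O)OC[C@@H]1[C@H](O)/C=C(\C)CC/C=C(/C(=O)OC)C(OC)OC | intermediate
14 | methyl (2E,6E)-2-(dimethoxymethyl)-7-[(2R,3R)-3-(hydroxymethyl)-4-methylidene-5-oxooxolan-2-yl]-6-methylhepta-2,6-dienoate (trans lactone) | OC[C@H]1C(=C)C(=O)O[C@@H]1/C=C(\C)CC/C=C(/C(=O)OC)C(OC)OC | intermediate
15 | tert-butyldiphenylsilyl ether of 14 | CC(C)(C)[Si](OC[C@H]1C(=C)C(=O)O[C@@H]1/C=C(\C)CC/C=C(/C(=O)OC)C(OC)OC)(c1ccccc1)c1ccccc1 | intermediate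
16 | methyl (2E,6E)-7-[(2R,3R)-3-{[tert-butyl(diphenyl)silyl]oxymethyl}-4-methylidene-5-oxooxolan-2-yl]-2-formyl-6-methylhepta-2,6-dienoate | CC(C)(C)[Si](OC[C@H]1C(=C)C(=O)O[C@@H]1/C=C(\C)CC/C=C(/C(=O)OC)C=O)(c1ccccc1)c1ccccc1 | intermediate
17 | methyl (2Z)-3-acetoxy-2-{(4E)-1-bromo-5-[(2R,3R)-3-{[tert-butyl(diphenyl)silyl]oxymethyl}-4-methylidene-5-oxooxolan-2-yl]-4-methylpent-4-en-1-yl}prop-2-enoate, both C1 epimers | CC(C)(C)[Si](OC[C@H]1C(=C)C(=O)O[C@@H]1/C=C(\C)CCC(Br)/C(C(=O)OC)=C\OC(C)=O)(c1ccccc1)c1ccccc1 | intermediate
18 | methyl (2Z)-3-acetoxy-2-{(4E)-1-bromo-5-[(2R,3R)-3-(hydroxymethyl)-4-methylidene-5-oxooxolan-2-yl]-4-methylpent-4-en-1-yl}prop-2-enoate, both C1 epimers | OC[C@H]1C(=C)C(=O)O[C@@H]1/C=C(\C)CCC(Br)/C(C(=O)OC)=C\OC(C)=O | intermediate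
19 | methyl (2Z)-3-acetoxy-2-{(4E)-1-bromo-5-[(2R,3S)-3-formyl-4-methylidene-5-oxooxolan-2-yl]-4-methylpent-4-en-1-yl}prop-2-enoate, both C1 epimers (key-step precursor) | O=C[C@H]1C(=C)C(=O)O[C@@H]1/C=C(\C)CCC(Br)/C(C(=O)OC)=C\OC(C)=O | intermediate
20 | allylchromium dichloride from 19 (chromium on C1, solvent ligands omitted) | O=C[C@H]1C(=C)C(=O)O[C@@H]1/C=C(\C)CCC([Cr](Cl)Cl)/C(C(=O)OC)=C\OC(C)=O | intermediate
21 | methyl 9α-acetoxy-8β-hydroxygermacra-1(10),4E,11(13)-trien-6α,12-olid-14-oate (7α-H; C2 and C9 cis across C1=C10; key-step product) | O[C@H]1[C@H]2C(=C)C(=O)O[C@@H]2/C=C(\C)CC/C=C(/C(=O)OC)[C@@H]1OC(C)=O | intermediate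
22 | methyl 2-(hydroxymethyl)acrylate | C=C(CO)C(=O)OC | starting material
23 | methyl 2-{[tert-butyl(dimethyl)silyl]oxymethyl}acrylate | C=C(CO[Si](C)(C)C(C)(C)C)C(=O)OC | intermediate
24 | lithium 2-{[tert-butyl(dimethyl)silyl]oxymethyl}acrylate | [Li+].C=C(CO[Si](C)(C)C(C)(C)C)C([O-])=O | intermediate
25 | 2-{[tert-butyl(dimethyl)silyl]oxymethyl}acrylic acid | C=C(CO[Si](C)(C)C(C)(C)C)C(=O)O | intermediate
26 | mixed anhydride of 25 with 2,4,6-trichlorobenzoic acid | C=C(CO[Si](C)(C)C(C)(C)C)C(=O)OC(=O)c1c(Cl)cc(Cl)cc1Cl | intermediate
27 | methyl (6R,7S,8S,9S)-9α-acetoxy-8β-(2-{[tert-butyl(dimethyl)silyl]oxymethyl}acryloyloxy)germacra-1(10),4E,11(13)-trien-6α,12-olid-14-oate | C=C(CO[Si](C)(C)C(C)(C)C)C(=O)O[C@H]1[C@H]2C(=C)C(=O)O[C@@H]2/C=C(\C)CC/C=C(/C(=O)OC)[C@@H]1OC(C)=O | intermediate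
28 | methyl (6R,7S,8S,9S)-9α-acetoxy-8β-[2-(hydroxymethyl)acryloyloxy]germacra-1(10),4E,11(13)-trien-6α,12-olid-14-oate | C=C(CO)C(=O)O[C@H]1[C@H]2C(=C)C(=O)O[C@@H]2/C=C(\C)CC/C=C(/C(=O)OC)[C@@H]1OC(C)=O | target

## Step count and least certain steps

Total: 17 steps. Longest linear sequence: 14 steps (1–4, 6–13, 16, 17). The precursor 19 is reached in 12 steps.

**Step 13 (key step, proposed new method).**
- What may go wrong: acetyl migration from O9 to the O8 chromium alkoxide or during work-up; poor facial selectivity at C8, since the chair fixes only the 8,9 relationship; intermolecular coupling or simple reduction of the bromide; enolisation at C7 before the ring closes.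
- Fallback with known chemistry (pinacol closure of the same bond): from 16, HF·pyridine should give the hydroxy formyl enoate F1 and Dess–Martin oxidation the dialdehyde F2. An intramolecular pinacol coupling with low-valent titanium (TiCl3(DME)1.5, Zn–Cu couple, DME, rt, high dilution) should close C8–C9 to the ring diol F3. After separation of the 8β,9α isomer, acetylation of the less hindered allylic 9-hydroxyl (Ac2O, 2,4,6-collidine, −20 °C) returns to the route at 21.

**Step 10.**
- What may go wrong: the addition may stop at the 1,2-adduct, hydrogen bromide formed in the flask may add to the C4=C5 alkene, or the silyl ether may be cleaved by the acyl bromide.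
- Fallback (stepwise): from 16, conjugate hydrobromination (HBr, CH2Cl2, −40 °C) should give the β-bromo α-formyl ester F4, which is O-acetylated under acid catalysis (isopropenyl acetate, TsOH cat.) to rejoin at 17.

**Step 11.**
- What may go wrong: slow cleavage of the hindered silyl ether, with loss of the enol acetate or displacement of the allylic bromide during the long exposure.
- Fallback (change of protecting group and order): from 16, the silyl ether is removed before the bromide exists, giving F1. The alcohol is masked as its trifluoroacetate F5 ((CF3CO)2O, 2,6-lutidine, −20 °C), the acetyl bromide addition gives F6, and neutral methanolysis (MeOH, 0 °C) frees the alcohol to rejoin at 18.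

**Step 6.**
- What may go wrong: insufficient facial selectivity of the catalyst with this cyclic bromide and a β,β-disubstituted enal, or a racemic background reaction.
- Fallback (resolution): from 9 and 11, a Barbier allylation (Zn dust, THF/aq. NH4Cl) should give the anti adduct as a racemate, 13 with its enantiomer F7; step 7 then gives 14 with its enantiomer F8. Lipase-catalysed acetylation (Burkholderia cepacia lipase, vinyl acetate) either converts F8 into acetate F9 and leaves 14, or converts 14 into acetate F10, which the same lipase hydrolyses in buffer. Either way the route is rejoined at 14.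

**Step 7.**
- What may go wrong: an unfavourable or slow lactone equilibrium, or base-induced isomerisation of the exocyclic methylene into the ring.
- Fallback (through the open acid): from 13, LiOH (1.1 equiv, THF/H2O, 0 °C) should open the lactone to the lithium dihydroxy carboxylate F11. Selective silylation of the primary hydroxyl (t-BuPh2SiCl, imidazole, DMF) gives hydroxy acid F12 after mild acidic work-up, and F12 can lactonise only onto O6, which rejoins the route at 15.

## Further compounds

F1 | step 13 | methyl (2E,6E)-2-formyl-7-[(2R,3R)-3-(hydroxymethyl)-4-methylidene-5-oxooxolan-2-yl]-6-methylhepta-2,6-dienoate | OC[C@H]1C(=C)C(=O)O[C@@H]1/C=C(\C)CC/C=C(/C(=O)OC)C=O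
F2 | step 13 | methyl (2E,6E)-2-formyl-7-[(2R,3S)-3-formyl-4-methylidene-5-oxooxolan-2-yl]-6-methylhepta-2,6-dienoate | O=C[C@H]1C(=C)C(=O)O[C@@H]1/C=C(\C)CC/C=C(/C(=O)OC)C=O
F3 | step 13 | methyl 8β,9α-dihydroxygermacra-1(10),4E,11(13)-trien-6α,12-olid-14-oate (21 without the acetyl group) | O[C@H]1[C@H]2C(=C)C(=O)O[C@@H]2/C=C(\C)CC/C=C(/C(=O)OC)[C@@H]1O
F4 | step 10 | β-bromo α-formyl ester from 16 (aldehyde tautomer, C1 and C10 epimers) | CC(C)(C)[Si](OC[C@H]1C(=C)C(=O)O[C@@H]1/C=C(\C)CCC(Br)C(C=O)C(=O)OC)(c1ccccc1)c1ccccc1
F5 | step 11 | trifluoroacetate of F1 | O=C(OC[C@H]1C(=C)C(=O)O[C@@H]1/C=C(\C)CC/C=C(/C(=O)OC)C=O)C(F)(F)F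
F6 | step 11 | trifluoroacetate of 18 | O=C(OC[C@H]1C(=C)C(=O)O[C@@H]1/C=C(\C)CCC(Br)/C(C(=O)OC)=C\OC(C)=O)C(F)(F)F
F7 | step 6 | enantiomer of 13 | C=C1C(=O)OC[C@H]1[C@@H](O)/C=C(\C)CC/C=C(/C(=O)OC)C(OC)OC
F8 | step 6 | enantiomer of 14 | OC[C@@H]1C(=C)C(=O)O[C@H]1/C=C(\C)CC/C=C(/C(=O)OC)C(OC)OC
F9 | step 6 | acetate of F8 | CC(=O)OC[C@@H]1C(=C)C(=O)O[C@H]1/C=C(\C)CC/C=C(/C(=O)OC)C(OC)OC
F10 | step 6 | acetate of 14 | CC(=O)OC[C@H]1C(=C)C(=O)O[C@@H]1/C=C(\C)CC/C=C(/C(=O)OC)C(OC)OC
F11 | step 7 | lithium dihydroxy carboxylate from 13 | [Li+].OC[C@H]([C@H](O)/C=C(\C)CC/C=C(/C(=O)OC)C(OC)OC)C(=C)C([O-])=O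
F12 | step 7 | primary tert-butyldiphenylsilyl ether of the hydroxy acid from F11 | CC(C)(C)[Si](OC[C@H]([C@H](O)/C=C(\C)CC/C=C(/C(=O)OC)C(OC)OC)C(=C)C(=O)O)(c1ccccc1)c1ccccc1
A1 | alternative 1 | cis-anti-cis tricyclic photoadduct | COC(=O)[C@]12[C@@H]3CC[C@]3(C)[C@H]1[C@H]1OC(=O)C[C@@H]1[C@H](O[Si](C)(C)C(C)(C)C)C2=O
A2 | alternative 1 | bicyclic enone ester | COC(=O)C1=C[C@H]2OC(=O)C[C@@H]2[C@H](O[Si](C)(C)C(C)(C)C)C1=O
A3 | alternative 1 | 1-methylcyclobutene | CC1=CCC1
A4 | alternative 2 | (1(10)-cis,4E)-cyclodecadien-9-one with C6 ether and C7 side chain | O=C1C[C@@H](C(=C)CO[Si](C)(C)C(C)(C)C)[C@H](OCc2ccc(OC)cc2)/C=C(\C)CC/C=C1/COCc1ccc(OC)cc1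
A5 | alternative 3 | protected melampolide with 14-ester and saturated lactone α-carbon | CC(C)(C)[Si](C)(C)O[C@H]1[C@H]2CC(=O)O[C@@H]2/C=C(\C)CC/C=C(/C(=O)OC)[C@@H]1OCc1ccc(OC)cc1
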